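Numbering: furanone O1, C2(=O), C3, C4(Br), C5, exocyclic C6, carbinol C1'. Retrosynthetic cuts, in order: O–Ac; C6–H back to C6–Br (5‑dibromomethylene lactone); both C6–Br (5‑methylene lactone); then O1–C5, C3=C4 and C4–Br together; last C1'–C3.
Forward: butanal and ethyl diazoacetate give the C1'–C3–C2 chain. The only ring, the butenolide, is then assembled in one flask from this α‑diazo ester, propargyl acetate and Br2. C6 is brominated twice, one Br is taken off again, and Si is exchanged for Ac.
Enabling feature: ring atoms O1–C2–C3 are a carboxyl group with its α‑carbon, which is a C/O three‑atom unit once C3 is a diazo (carbene) carbon, and C4–C5(–C6) is a propargyl unit. Joined at C3–C4 they form the allene C3=C4=C5, whose central carbon is the ring carbon that bears Br and whose terminus C5 closes a five‑membered ring with the ester oxygen.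
Stereochemistry: C1' (R) comes from a catalyst‑controlled asymmetric diazo‑aldol addition and is carried as OTBS. The contra‑steric 5E alkene comes from Pd‑catalysed removal of the less hindered C6–Br (syn to O1) of the dibromomethylene lactone.

Key step: step 3

Remark: the SMILES is read as (1'R,5E), with the exocyclic Br syn to C4–Br and anti to O1. This less stable isomer is made late and kept from light, bromide ion and nucleophilic bases.

Step 1
Reactants: 1 butanal; 2 ethyl diazoacetate
Product: 3 ethyl (3R)-2-diazo-3-hydroxyhexanoate
Conditions: ProPhenol ligand (5 mol %, the antipode that maps onto the R carbinol), Bu2Mg (10 mol %), cis-1,2-cyclopentanediol (5 mol %), THF, −20 °C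
Reagents that add atoms: none
Why: Direct catalytic asymmetric aldol addition of the acidic diazoacetate C–H to the aldehyde inside the dinuclear Mg–ProPhenol pocket, a reaction type shown for aliphatic aldehydes, should set C1' as R by catalyst control.

Step 2
Reactants: 3 ethyl (3R)-2-diazo-3-hydroxyhexanoate
Product: 4 ethyl (3R)-3-(tert-butyldimethylsilyloxy)-2-diazohexanoate
Conditions: TBSCl, imidazole, DMF, rt
Reagents that add atoms: tert-butyldimethylsilyl chloride, CC(C)(C)[Si](C)(C)Cl
Why: Standard silylation under mildly basic conditions spares the acid-sensitive diazo group and replaces the OH, which would quench a metal carbene, with a bulky, poorly leaving and poorly nucleophilic OTBS group.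

Step 3
Reactants: 4 ethyl (3R)-3-(tert-butyldimethylsilyloxy)-2-diazohexanoate; 5 propargyl acetate
Product: 9 4-bromo-3-[(1R)-1-(tert-butyldimethylsilyloxy)butyl]-5-methylenefuran-2(5H)-one, via 3-alkynoate 6 (not isolated), via allenoate 7 (not isolated), via acetoxymethyl bromobutenolide 8 (not isolated)
Conditions: 5 (1.1 equiv), CuI (10 mol %), 2,2'-bipyridine (10 mol %), K2CO3 (20 mol %), MeCN, 0 °C→rt, 4 added over 4 h; evaporate, CH2Cl2, Br2 (1.0 equiv), −20 °C; DBU (1.2 equiv), 0 °C
Reagents that add atoms: bromine, BrBr
Why: Proposed new method: the copper(I) acetylide of 5 takes up diazo ester 4 with loss of N2, the alkynyl ligand migrates to the carbene carbon (C3–C4 bond), and protonation followed by a carbonate-mediated 1,3-H shift leads through 6 to allenoate 7 (C3=C4=C5). Br2 then attacks the ester-remote, more electron-rich C4=C5 π bond at the central carbon (C4–Br), the ester carbonyl oxygen closes the butenolide ring on C5 in a 5-endo-trig mode (O1–C5 bond), bromide removes the ethyl group from the alkoxy-oxocarbenium ion to give 8, and DBU expels acetate by E1cB through the 2-oxidofuran to give 9. The closest known reaction types are the copper-catalysed coupling of α-alkyl-α-diazo esters that carry β-hydrogens with terminal alkynes to 2,4-disubstituted allenoates and the halolactonisation of 2,3-allenoates to 4-halobutenolides; new are their merger in one flask and the β-silyloxy, δ-acetoxy substitution. No lasting stereocentre is made: the allene axis, C3 of 6 and C5 of 8 are uncontrolled and vanish in 9, while C1' stays R because its C–O and C–H bonds are not touched. The step needs alkynyl migration to beat the 1,2-hydride shift of C1'–H in the copper carbene, which the pre-bound acetylide (an intramolecular migration), slow addition of 4 and low temperature should secure, and it needs the ester oxygen to beat the silyl ether oxygen at C5, which the bulk and low basicity of OTBS should secure. Regiochemistry is fixed by the substrates, since only the terminal alkyne carbon is bound to copper and only C5 can be reached by the carbonyl oxygen in a five-membered closure.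

Step 4
Reactants: 9 4-bromo-3-[(1R)-1-(tert-butyldimethylsilyloxy)butyl]-5-methylenefuran-2(5H)-one
Product: 11 (5Z)-4-bromo-5-(bromomethylene)-3-[(1R)-1-(tert-butyldimethylsilyloxy)butyl]furan-2(5H)-one, via tribromide 10 (not isolated)
Conditions: Br2 (1.05 equiv), CH2Cl2, −78→0 °C; Et3N (1.5 equiv), 0 °C
Reagents that add atoms: bromine, BrBr
Why: Addition of Br2 to the most electron-rich alkene (the exocyclic enol-ester C5=C6) and base-induced loss of HBr is the standard bromination–dehydrobromination of 5-methylenebutenolides; the Z isomer should prevail for steric reasons, but this geometry is erased in step 5.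

Step 5
Reactants: 11 (5Z)-4-bromo-5-(bromomethylene)-3-[(1R)-1-(tert-butyldimethylsilyloxy)butyl]furan-2(5H)-one
Product: 13 4-bromo-5-(dibromomethylene)-3-[(1R)-1-(tert-butyldimethylsilyloxy)butyl]furan-2(5H)-one, via tetrabromide 12 (not isolated)
Conditions: Br2 (1.2 equiv), CH2Cl2, rt; evaporate; Et3N (1.5 equiv), CH2Cl2, 0 °C
Reagents that add atoms: bromine, BrBr
Why: A second bromination–dehydrobromination cycle on the same exocyclic alkene should work because the C6–H of 12, acidified by two bromines, is lost together with the tertiary C5–Br in an E2 elimination that restores conjugation.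

Step 6
Reactants: 13 4-bromo-5-(dibromomethylene)-3-[(1R)-1-(tert-butyldimethylsilyloxy)butyl]furan-2(5H)-one
Product: 14 (5E)-4-bromo-5-(bromomethylene)-3-[(1R)-1-(tert-butyldimethylsilyloxy)butyl]furan-2(5H)-one
Conditions: Pd(PPh3)4 (5 mol %), Bu3SnH (1.05 equiv, slow addition), toluene, 0 °C→rt, dark
Reagents that add atoms: none
Why: In the Pd(0)-catalysed hydrogenolysis of a 1,1-dibromoalkene with a tin hydride, oxidative addition should take the less hindered C6–Br (syn to O1, anti to C4) and hydride delivery goes with retention, so the remaining Br is syn to C4–Br (5E), while C4–Br is shielded by the CH(OTBS)Pr group and by the neighbouring C6–Br.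

Step 7
Reactants: 14 (5E)-4-bromo-5-(bromomethylene)-3-[(1R)-1-(tert-butyldimethylsilyloxy)butyl]furan-2(5H)-one
Product: 15 acetoxyfimbrolide, (1R)-1-[(5E)-4-bromo-5-(bromomethylidene)-2-oxo-2,5-dihydrofuran-3-yl]butyl acetate
Conditions: Ac2O (3 equiv), Cu(OTf)2 (5 mol %), CH2Cl2, 0 °C→rt, dark
Reagents that add atoms: acetic anhydride, CC(=O)OC(C)=O
Why: Lewis-acid-catalysed acetolysis of the silyl ether (O-acylation, then loss of silicon as its acetate) exchanges Si for Ac at oxygen without breaking the C1'–O bond, so R is retained, and it avoids the nucleophilic bases, fluoride and bromide that could add to C6 and isomerise the 5E alkene.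

Compound list
1 | butanal | CCCC=O | starting material
2 | ethyl diazoacetate | CCOC(=O)C=[N+]=[N-] | starting material
3 | ethyl (3R)-2-diazo-3-hydroxyhexanoate | CCC[C@@H](O)C(=[N+]=[N-])C(=O)OCC | intermediate
4 | ethyl (3R)-3-(tert-butyldimethylsilyloxy)-2-diazohexanoate | CCC[C@@H](O[Si](C)(C)C(C)(C)C)C(=[N+]=[N-])C(=O)OCC | intermediate
5 | propargyl acetate (prop-2-yn-1-yl acetate) | C#CCOC(C)=O | starting material
6 | ethyl 5-acetoxy-2-[(1R)-1-(tert-butyldimethylsilyloxy)butyl]pent-3-ynoate (3-alkynoate, C2 epimers) | CCC[C@@H](O[Si](C)(C)C(C)(C)C)C(C#CCOC(C)=O)C(=O)OCC | intermediate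
7 | ethyl 5-acetoxy-2-[(1R)-1-(tert-butyldimethylsilyloxy)butyl]penta-2,3-dienoate (allenoate, both axial isomers) | CCC[C@@H](O[Si](C)(C)C(C)(C)C)C(=C=CCOC(C)=O)C(=O)OCC | intermediate
8 | {3-bromo-4-[(1R)-1-(tert-butyldimethylsilyloxy)butyl]-5-oxo-2,5-dihydrofuran-2-yl}methyl acetate (C5 epimers) | CCC[C@@H](O[Si](C)(C)C(C)(C)C)C1=C(Br)C(COC(C)=O)OC1=O | intermediate
9 | 4-bromo-3-[(1R)-1-(tert-butyldimethylsilyloxy)butyl]-5-methylenefuran-2(5H)-one | CCC[C@@H](O[Si](C)(C)C(C)(C)C)C1=C(Br)C(=C)OC1=O | intermediate
10 | 4,5-dibromo-5-(bromomethyl)-3-[(1R)-1-(tert-butyldimethylsilyloxy)butyl]furan-2(5H)-one (tribromide, C5 epimers) | CCC[C@@H](O[Si](C)(C)C(C)(C)C)C1=C(Br)C(Br)(CBr)OC1=O | intermediate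
11 | (5Z)-4-bromo-5-(bromomethylene)-3-[(1R)-1-(tert-butyldimethylsilyloxy)butyl]furan-2(5H)-one | CCC[C@@H](O[Si](C)(C)C(C)(C)C)C1=C(Br)/C(=C/Br)OC1=O | intermediate
12 | 4,5-dibromo-5-(dibromomethyl)-3-[(1R)-1-(tert-butyldimethylsilyloxy)butyl]furan-2(5H)-one (tetrabromide, C5 epimers) | CCC[C@@H](O[Si](C)(C)C(C)(C)C)C1=C(Br)C(Br)(C(Br)Br)OC1=O | intermediate
13 | 4-bromo-5-(dibromomethylene)-3-[(1R)-1-(tert-butyldimethylsilyloxy)butyl]furan-2(5H)-one | CCC[C@@H](O[Si](C)(C)C(C)(C)C)C1=C(Br)C(=C(Br)Br)OC1=O | intermediate
14 | (5E)-4-bromo-5-(bromomethylene)-3-[(1R)-1-(tert-butyldimethylsilyloxy)butyl]furan-2(5H)-one | CCC[C@@H](O[Si](C)(C)C(C)(C)C)C1=C(Br)/C(=C\Br)OC1=O | intermediate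
15 | acetoxyfimbrolide, (1R)-1-[(5E)-4-bromo-5-(bromomethylidene)-2-oxo-2,5-dihydrofuran-3-yl]butyl acetate | CCC[C@@H](OC(C)=O)C1=C(Br)/C(=C\Br)OC1=O | target

Total step count: 7. Longest linear sequence: 7 (steps 1–7; 5 is bought).

Steps most likely to fail

Step 3 (proposed new method). The 1,2-hydride shift of C1'–H in the copper carbene may outrun alkynyl migration. Acetate may be lost too early from the propargyl/allenyl anion during the base-mediated isomerisation. The silyl ether oxygen may also compete with the ester oxygen in the bromocyclisation.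
The fallback uses known chemistry, sets out from 4 and comes back at 14, so steps 4–6 are bypassed.
- Oxidation of 4 with dimethyldioxirane in acetone should give ethyl (3R)-3-(tert-butyldimethylsilyloxy)-2-oxohexanoate F1.
- Ramirez olefination (CBr4, PPh3, CH2Cl2, 0 °C) should give ethyl (3R)-2-(dibromomethylene)-3-(tert-butyldimethylsilyloxy)hexanoate F2.
- Sonogashira mono-coupling with trimethylsilylacetylene (Pd(PPh3)4, CuI, Et3N) should occur at the less hindered C–Br, anti to the CH(OTBS)Pr group and syn to the ester, giving ethyl (2E)-3-bromo-2-[(1R)-1-(tert-butyldimethylsilyloxy)butyl]-5-(trimethylsilyl)pent-2-en-4-ynoate F3.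
- LiOH in aqueous THF at 0 °C should remove the ethyl and the C-silyl groups to give (2E)-3-bromo-2-[(1R)-1-(tert-butyldimethylsilyloxy)butyl]pent-2-en-4-ynoic acid F4.
- NBS and KHCO3 in CH2Cl2–H2O should then close the lactone by anti 5-exo-dig bromolactonisation of the terminal alkyne. This places O1 and Br trans and so leads to 14.

Step 6. Oxidative addition may take place at C4–Br, a second hydrogenolysis may follow, or a radical-chain reduction may erode chemo- and stereoselectivity.
The fallback sets out from 11 and comes back at 14, skipping step 5. Irradiation of 11 with near-UV/visible light in MeCN should set up a Z/E photostationary mixture, behaviour that is typical of 5-(bromomethylene)butenolides. Compound 14 is separated by chromatography in the dark and recovered 11 is irradiated again. No new compound is made (F0).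

Step 7. Acid-promoted E→Z isomerisation through the O-activated furanone, or ionisation at C1', may occur during the Lewis-acid acetolysis.
The fallback sets out from 14 and comes back at 15. HF·pyridine in THF should give (5E)-4-bromo-5-(bromomethylene)-3-[(1R)-1-hydroxybutyl]furan-2(5H)-one F5. This is acetylated under neutral conditions by a lipase (triacylglycerol lipase class, e.g. from Burkholderia cepacia) with vinyl acetate in MTBE in the dark. By the empirical size rule for secondary alcohols the R alcohol is the fast-reacting enantiomer, so the enzyme should also raise the enantiomeric purity.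

Further compounds
F1 | step 3 | ethyl (3R)-3-(tert-butyldimethylsilyloxy)-2-oxohexanoate | CCC[C@@H](O[Si](C)(C)C(C)(C)C)C(=O)C(=O)OCC
F2 | step 3 | ethyl (3R)-2-(dibromomethylene)-3-(tert-butyldimethylsilyloxy)hexanoate | CCC[C@@H](O[Si](C)(C)C(C)(C)C)C(=C(Br)Br)C(=O)OCC
F3 | step 3 | ethyl (2E)-3-bromo-2-[(1R)-1-(tert-butyldimethylsilyloxy)butyl]-5-(trimethylsilyl)pent-2-en-4-ynoate | CCC[C@@H](O[Si](C)(C)C(C)(C)C)/C(C(=O)OCC)=C(Br)/C#C[Si](C)(C)C
F4 | step 3 | (2E)-3-bromo-2-[(1R)-1-(tert-butyldimethylsilyloxy)butyl]pent-2-en-4-ynoic acid | CCC[C@@H](O[Si](C)(C)C(C)(C)C)/C(C(=O)O)=C(Br)/C#C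
F0 | step 6 | none | none
F5 | step 7 | (5E)-4-bromo-5-(bromomethylene)-3-[(1R)-1-hydroxybutyl]furan-2(5H)-one | CCC[C@@H](O)C1=C(Br)/C(=C\Br)OC1=O
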